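**Plan**

1. Numbering: chromene numbers for the bicycle (O1, C2, C3, C4, C4a, C5, C6, C7, C8, C8a); drimane numbers with primes for the decalin (C9' is bonded to C2).
2. Retrosynthesis: the C6 enone comes from an allylic silyl ether, and C3=C4–CH2OAc from a C4 ketone through its C3 enol triflate. The cyclohexene ring is then cut at C5–C6 and C4a–C8a (retro-[4+2]), which also opens the pyranone, because O1–C2–C3–C4 is the tether between diene terminus C8a and dienophile carbon C4a.
3. Enabling feature: ring C4a–C5–C6–C7–C8–C8a carries oxygen at C6 and at C8a, 1,4 across the C7=C8 double bond (the pattern of a 1,4-dioxygenated diene adduct), and C4a sits next to C4, which can be a ketone that activates C4a=C5.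
4. Forward order: ring B of drimenol is adjusted first (C6' oxidation, α-epoxidation, Wharton transposition; steps 1–6). The chain is then grown at C2 (acetate aldol, O-allylation, cross-metathesis, silyl dienol ether; steps 7–10). Both new rings arise together in step 11, followed by C3=C4/CH2OAc (steps 12–14) and the enone (steps 15–16).
5. Stereochemistry: C5', C9', C10' come from drimenol; C8' from α-face epoxidation, kept through the Wharton step; C2 from a Felkin-type aldol addition; C4a and C8a from the cycloaddition under control of C2.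

Key step: step 11

Remark: (−)-drimenol is taken as a purchasable chiral-pool material; Dr stands for the decalin residue bonded through C9' (8'α-triethylsilyloxy, C6'=C7', 4',4',8',10'-tetramethyl); the C6 configuration drawn for the silyl ether intermediates is the expected one and is erased in the last step.

Step 1
Reactants: 1 (−)-drimenol
Product: 2 drimenol triethylsilyl ether
Conditions: Et3SiCl, imidazole, CH2Cl2, 0 °C to rt
Reagents that add atoms: chlorotriethylsilane CC[Si](Cl)(CC)CC
Why: Standard silylation of the primary alcohol; the triethylsilyl ether should survive the basic oxidations of ring B and can later be oxidised directly.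

Step 2
Reactants: 2 drimenol triethylsilyl ether
Product: 3 11'-triethylsilyloxy-drim-7'-en-6'-one
Conditions: Rh2(cap)4 (cat., cap = caprolactamate), t-BuOOH, K2CO3, CH2Cl2, rt
Reagents that add atoms: tert-butyl hydroperoxide CC(C)(C)OO
Why: Radical allylic C–H oxidation (dirhodium-catalysed hydroperoxide oxidation) should attack the ring methylene C6' next to the trisubstituted alkene, the tertiary C9'–H between two fully substituted carbons being shielded, to give the conjugated enone.

Step 3
Reactants: 3 11'-triethylsilyloxy-drim-7'-en-6'-one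
Product: 4 7'α,8'α-epoxy-11'-triethylsilyloxy-driman-6'-one
Conditions: 30% H2O2, NaOH, MeOH/CH2Cl2, 0 °C
Reagents that add atoms: hydrogen peroxide OO
Why: Weitz–Scheffer nucleophilic epoxidation; hydroperoxide should add to C8' from the α-face, opposite the axial C10' methyl group, which sets the C8' oxygen α and the C8' methyl β.

Step 4
Reactants: 4 7'α,8'α-epoxy-11'-triethylsilyloxy-driman-6'-one
Product: 5 11'-triethylsilyloxy-drim-6'-en-8'α-ol
Conditions: N2H4·H2O, AcOH (cat.), MeOH, 0 °C to rt
Reagents that add atoms: none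
Why: Wharton transposition (hydrazone, epoxide opening to a vinyldiazene, loss of N2) moves the alkene to C6'=C7' and leaves the C8'–O bond untouched, so the tertiary 8'α-alcohol is delivered with retention.

Step 5
Reactants: 5 11'-triethylsilyloxy-drim-6'-en-8'α-ol
Product: 6 8'α,11'-bis(triethylsilyloxy)drim-6'-ene
Conditions: Et3SiOTf, 2,6-lutidine, CH2Cl2, −78 to 0 °C
Reagents that add atoms: triethylsilyl trifluoromethanesulfonate CC[Si](CC)(CC)OS(=O)(=O)C(F)(F)F
Why: Silyl triflate with a hindered base silylates the tertiary allylic alcohol without ionising it; the bulky, non-chelating ether also serves the facial control in step 7.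

Step 6
Reactants: 6 8'α,11'-bis(triethylsilyloxy)drim-6'-ene
Product: 7 8'α-triethylsilyloxy-drim-6'-en-11'-al
Conditions: (COCl)2, DMSO, CH2Cl2, −78 to −30 °C; Et3N, −78 °C
Reagents that add atoms: none
Why: Swern oxidation acts directly on the primary triethylsilyl ether (exchange to the alkoxysulfonium salt) and leaves the tertiary silyl ether; low temperature should prevent β-elimination and epimerisation at C9'.

Step 7
Reactants: 7 8'α-triethylsilyloxy-drim-6'-en-11'-al; 8 N-methoxy-N-methylacetamide
Product: 10 (2R)-β-hydroxy amide Dr–CH(OH)–CH2–C(O)N(OMe)Me, via lithium enolate 9 (not isolated)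
Conditions: LiN(iPr)2, THF, −78 °C; then 7, −78 °C; aq NH4Cl at −78 °C
Reagents that add atoms: none
Why: Aldol addition of a preformed amide enolate under non-chelating conditions (Felkin–Anh): the β-face of the aldehyde is screened by the axial methyl groups on C8' and C10', and the enolate should enter from the α-face anti to the C9'–C8' bond that carries the bulky silyloxy group, which sets C2 as R.

Step 8
Reactants: 10 (2R)-β-hydroxy amide; 11 allyl ethyl carbonate
Product: 12 (2R)-β-allyloxy amide Dr–CH(OCH2CH=CH2)–CH2–C(O)N(OMe)Me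
Conditions: Pd2(dba)3 (cat.), dppb, THF, 65 °C
Reagents that add atoms: none
Why: Palladium-catalysed decarboxylative O-allylation (Tsuji–Trost type) under neutral conditions: ethoxide released from the carbonate deprotonates the carbinol and the alkoxide captures the π-allylpalladium cation, so no stoichiometric strong base is present that could cause retro-aldol cleavage.

Step 9
Reactants: 12 (2R)-β-allyloxy amide; 13 methacrolein
Product: 14 (E)-enal Dr–CH[OCH2CH=C(CH3)CHO]–CH2–C(O)N(OMe)Me
Conditions: second-generation Hoveyda–Grubbs catalyst RuCl2(H2IMes)(=CH-C6H4-2-OiPr) (cat.), excess 13, CH2Cl2, 40 °C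
Reagents that add atoms: none
Why: Olefin cross-metathesis of the terminal allyl ether with excess methacrolein should give the E-configured trisubstituted enal; the hindered ring alkene C6'=C7' does not take part.

Step 10
Reactants: 14 (E)-enal
Product: 15 (1E,3Z)-silyl dienol ether Dr–CH[OCH=CH–C(CH3)=CH–OSiMe2tBu]–CH2–C(O)N(OMe)Me
Conditions: t-BuMe2SiOTf, Et3N, Et2O, −78 to 0 °C
Reagents that add atoms: tert-butyldimethylsilyl trifluoromethanesulfonate CC(C)(C)[Si](C)(C)OS(=O)(=O)C(F)(F)F
Why: Soft enolisation (silyl triflate/amine) removes a γ-proton at the oxygen-bearing C8a to give the 1-silyloxy-4-alkoxy diene; the amide is not enolised under these conditions, the alkoxy group is expected to favour the 3Z enol ether (syn effect), and C6=C7 forms E from the s-trans enal.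

Step 11
Reactants: 15 (1E,3Z)-silyl dienol ether; 16 vinylmagnesium bromide
Product: 18 cis-fused cycloadduct 2-Dr-6-silyloxy-7-methyl-hexahydrochromen-4-one, via trienone 17 (not isolated)
Conditions: CH2=CHMgBr, THF, −78 to −20 °C; cold aq NaH2PO4, extraction; then toluene, BHT, 100 °C
Reagents that add atoms: none
Why: Vinyl addition to the N-methoxy-N-methylamide gives, after collapse of the chelated tetrahedral intermediate on quench, trienone 17, in which a 1-silyloxy-4-alkoxy diene and a vinyl ketone are joined by the four-atom tether O1–C2–C3–C4; heating should trigger a concerted, suprafacial intramolecular Diels–Alder reaction, the closest known type being the cyclisation of 1,7,9-decatrien-3-ones to cis-octalones. The cyclohexene ring C4a–C5–C6–C7–C8–C8a closes by the two new bonds C5–C6 and C4a–C8a ([4+2] mode), and the tetrahydropyran-4-one ring O1–C2–C3–C4–C4a–C8a closes with the same C4a–C8a bond (fused mode, tether on the diene terminus and on the inner dienophile carbon). The cis ring fusion at C4a and C8a follows from the tether: the 3Z enol ether holds O1 inside the diene, so the ketone can reach C4a only in the exo arrangement (a 3E diene would give the same fusion through the endo arrangement). The diene face is chosen by C2, whose drimanyl group takes the outward position on the tether, so that H2, H4a and H8a should end up mutually cis. C6 follows the E geometry of the silyl enol ether and is of no consequence, because it becomes the carbonyl carbon. The step needs the cycloaddition to outrun β-elimination of the dienyloxy group and the hetero-Diels–Alder mode of the enone; the electron-rich diene matched with the enone and the entropic gain of the tether should secure this, and the regiochemistry is fixed by the tether.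

Step 12
Reactants: 18 cis-fused cycloadduct
Product: 20 C3=C4 enol triflate, via potassium enolate 19 (not isolated)
Conditions: KN(SiMe3)2, THF, −78 °C; N-(5-chloro-2-pyridyl)triflimide, −78 to −40 °C
Reagents that add atoms: N-(5-chloro-2-pyridyl)bis(trifluoromethanesulfonimide) ClC1=CN=C(C=C1)N(S(=O)(=O)C(F)(F)F)S(=O)(=O)C(F)(F)F
Why: Kinetic deprotonation at the less hindered C3 methylene (C4a–H is tertiary and at the ring fusion) and O-triflation of the enolate fix the C3=C4 double bond; at −78 °C neither epimerisation at C4a nor β-elimination of O1 should occur.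

Step 13
Reactants: 20 C3=C4 enol triflate; 21 (tributylstannyl)methanol
Product: 22 allylic alcohol (4-hydroxymethyl-2H-chromene)
Conditions: Pd(PPh3)4 (cat.), LiCl, dioxane, 90 °C
Reagents that add atoms: none
Why: Stille coupling of the alkenyl triflate with the hydroxymethylstannane (chloride additive) installs the CH2OH carbon on C4 and keeps the double bond at C3=C4.

Step 14
Reactants: 22 allylic alcohol
Product: 23 allylic acetate
Conditions: Ac2O, pyridine, DMAP (cat.), CH2Cl2, 0 °C
Reagents that add atoms: acetic anhydride CC(=O)OC(C)=O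
Why: Routine acetylation of the only free (primary allylic) hydroxyl group.

Step 15
Reactants: 23 allylic acetate
Product: 24 diol (C6–OH and C8'–OH free)
Conditions: HF·pyridine, pyridine, THF, 0 °C to rt
Reagents that add atoms: none
Why: Buffered HF·pyridine cleaves the secondary allylic tert-butyldimethylsilyl ether and the tertiary triethylsilyl ether, leaves the acetate, and should not be acidic enough to ionise the tertiary allylic alcohol.

Step 16
Reactants: 24 diol
Product: 25 CNP0180075.1 (target)
Conditions: MnO2, CH2Cl2, rt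
Reagents that add atoms: none
Why: MnO2 oxidises the secondary allylic alcohol at C6 to the enone; the tertiary alcohol cannot be oxidised and the acetate is inert.

**Compound list**

1 | (−)-drimenol, (5S,9S,10S)-drim-7-en-11-ol | OC[C@@H]1[C@@]2(C)CCCC(C)(C)[C@@H]2CC=C1C | starting material
2 | drimenol triethylsilyl ether | CC[Si](CC)(CC)OC[C@@H]1[C@@]2(C)CCCC(C)(C)[C@@H]2CC=C1C | intermediate
3 | 11'-triethylsilyloxy-drim-7'-en-6'-one | CC[Si](CC)(CC)OC[C@@H]1[C@@]2(C)CCCC(C)(C)[C@@H]2C(=O)C=C1C | intermediate
4 | 7'α,8'α-epoxy-11'-triethylsilyloxy-driman-6'-one | CC[Si](CC)(CC)OC[C@@H]1[C@@]2(C)CCCC(C)(C)[C@@H]2C(=O)[C@H]3O[C@@]13C | intermediate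
5 | 11'-triethylsilyloxy-drim-6'-en-8'α-ol | CC[Si](CC)(CC)OC[C@@H]1[C@@]2(C)CCCC(C)(C)[C@@H]2C=C[C@@]1(C)O | intermediate
6 | 8'α,11'-bis(triethylsilyloxy)drim-6'-ene | CC[Si](CC)(CC)OC[C@@H]1[C@@]2(C)CCCC(C)(C)[C@@H]2C=C[C@@]1(C)O[Si](CC)(CC)CC | intermediate
7 | 8'α-triethylsilyloxy-drim-6'-en-11'-al | O=C[C@@H]1[C@@]2(C)CCCC(C)(C)[C@@H]2C=C[C@@]1(C)O[Si](CC)(CC)CC | intermediate
8 | N-methoxy-N-methylacetamide | CC(=O)N(C)OC | starting material
9 | lithium enolate of 8 | [Li+].[O-]C(=C)N(C)OC | intermediate
10 | (2R)-β-hydroxy amide Dr–CH(OH)–CH2–C(O)N(OMe)Me | CON(C)C(=O)C[C@@H](O)[C@@H]1[C@@]2(C)CCCC(C)(C)[C@@H]2C=C[C@@]1(C)O[Si](CC)(CC)CC | intermediate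
11 | allyl ethyl carbonate | C=CCOC(=O)OCC | starting material
12 | (2R)-β-allyloxy amide | CON(C)C(=O)C[C@@H](OCC=C)[C@@H]1[C@@]2(C)CCCC(C)(C)[C@@H]2C=C[C@@]1(C)O[Si](CC)(CC)CC | intermediate
13 | methacrolein | CC(=C)C=O | starting material
14 | (E)-enal, 4-alkoxy-2-methylbut-2-enal ether of 10 | CON(C)C(=O)C[C@@H](OC/C=C(\C)C=O)[C@@H]1[C@@]2(C)CCCC(C)(C)[C@@H]2C=C[C@@]1(C)O[Si](CC)(CC)CC | intermediate
15 | (1E,3Z)-1-(tert-butyldimethylsilyloxy)-2-methyl-4-alkoxybuta-1,3-diene amide | CON(C)C(=O)C[C@@H](O/C=C\C(C)=C\O[Si](C)(C)C(C)(C)C)[C@@H]1[C@@]2(C)CCCC(C)(C)[C@@H]2C=C[C@@]1(C)O[Si](CC)(CC)CC | intermediate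
16 | vinylmagnesium bromide | C=C[Mg]Br | starting material
17 | trienone (vinyl ketone with the 1-silyloxy-4-alkoxy diene) | C=CC(=O)C[C@@H](O/C=C\C(C)=C\O[Si](C)(C)C(C)(C)C)[C@@H]1[C@@]2(C)CCCC(C)(C)[C@@H]2C=C[C@@]1(C)O[Si](CC)(CC)CC | intermediate
18 | cis-fused cycloadduct, 2-Dr-6-(tert-butyldimethylsilyloxy)-7-methyl-2,3,4a,5,6,8a-hexahydrochromen-4-one; H2, H4a, H8a cis; 6-OSi trans to O1 | O=C1C[C@H]([C@@H]3[C@@]4(C)CCCC(C)(C)[C@@H]4C=C[C@@]3(C)O[Si](CC)(CC)CC)O[C@@H]2C=C(C)[C@@H](O[Si](C)(C)C(C)(C)C)C[C@H]12 | intermediate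
19 | potassium C3=C4 enolate of 18 | [K+].[O-]C1=C[C@H]([C@@H]3[C@@]4(C)CCCC(C)(C)[C@@H]4C=C[C@@]3(C)O[Si](CC)(CC)CC)O[C@@H]2C=C(C)[C@@H](O[Si](C)(C)C(C)(C)C)C[C@H]12 | intermediate
20 | C3=C4 enol triflate | O=S(=O)(OC1=C[C@H]([C@@H]3[C@@]4(C)CCCC(C)(C)[C@@H]4C=C[C@@]3(C)O[Si](CC)(CC)CC)O[C@@H]2C=C(C)[C@@H](O[Si](C)(C)C(C)(C)C)C[C@H]12)C(F)(F)F | intermediate
21 | (tributylstannyl)methanol | CCCC[Sn](CCCC)(CCCC)CO | starting material
22 | 4-hydroxymethyl-2H-chromene (allylic alcohol) | OCC1=C[C@H]([C@@H]3[C@@]4(C)CCCC(C)(C)[C@@H]4C=C[C@@]3(C)O[Si](CC)(CC)CC)O[C@@H]2C=C(C)[C@@H](O[Si](C)(C)C(C)(C)C)C[C@H]12 | intermediate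
23 | allylic acetate, bis-silyl ether | CC(=O)OCC1=C[C@H]([C@@H]3[C@@]4(C)CCCC(C)(C)[C@@H]4C=C[C@@]3(C)O[Si](CC)(CC)CC)O[C@@H]2C=C(C)[C@@H](O[Si](C)(C)C(C)(C)C)C[C@H]12 | intermediate
24 | diol (6-hydroxy, 8'α-hydroxy) acetate | CC(=O)OCC1=C[C@H]([C@@H]3[C@@]4(C)CCCC(C)(C)[C@@H]4C=C[C@@]3(C)O)O[C@@H]2C=C(C)[C@@H](O)C[C@H]12 | intermediate
25 | CNP0180075.1 | CC(=O)OCC1=C[C@H]([C@@H]2[C@@]3(C)CCCC(C)(C)[C@@H]3C=C[C@@]2(C)O)O[C@@H]2C=C(C)C(=O)C[C@H]12 | target

**Totals**

Total step count: 16. Longest linear sequence: 16 steps (from 1).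

**Steps most likely to fail**

Step 11. What may go wrong: hydrolysis of the silyl dienol ether during the organomagnesium step and quench, or cycloaddition of the 3Z diene so slow that β-elimination of the dienyloxy group from the enone takes over. Fallback (sets out from 10, comes back at 18): the C6 oxygen is introduced after the cycloaddition and the diene is made robust and E-configured. Conjugate addition of the hydroxyl of 10 to but-3-yn-2-one (PMe3 cat., CH2Cl2) should give the (E)-β-alkoxy enone F1. Methylenation (Ph3P=CH2, THF) gives the 1-alkoxy-3-methylbuta-1,3-diene F2. CH2=CHMgBr and then heating in toluene give the trienone F3 and, through the endo mode, the cycloadduct F4 that has a CH2 group at C6. Allylic hydroxylation with SeO2/t-BuOOH (ring CH2 next to the methyl-bearing alkene carbon, oxygen delivered on the convex face) gives the allylic alcohol F5, and t-BuMe2SiCl/imidazole returns to 18.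

Step 8. What may go wrong: incomplete allylation of the very hindered C2 hydroxyl, or migration of the triethylsilyl group from the C8' oxygen to the C2 oxygen in the transient alkoxide. Fallback (sets out from 7, comes back at 12): the ether is formed at the aldehyde stage, so the hindered carbinol is never alkylated. 8 is converted with LiN(iPr)2/Me3SiCl into the silyl ketene N,O-acetal F6. Then 7, allyloxytrimethylsilane and F6 are combined with catalytic Me3SiOTf in CH2Cl2 at −78 °C (O-allyl oxocarbenium ion, then Mukaiyama-type addition, again expected from the α-face) to give 12 directly.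

Step 7. What may go wrong: poor or reversed facial selectivity of the enolate addition at C2. Fallback (sets out from 7, comes back at 10): the carbinol centre is set by hydride instead of carbon. The epimeric (2S)-alcohol F7 (or the mixture) is oxidised with Dess–Martin periodinane to the β-keto amide F8 and reduced with NaBH4 in MeOH at −40 °C. Hydride entering from the same open face that the enolate used gives the opposite carbinol configuration, that is 10.

**Further compounds**

F1 | step 11 | (E)-β-alkoxy enone from 10 and but-3-yn-2-one | CON(C)C(=O)C[C@@H](O/C=C/C(C)=O)[C@@H]1[C@@]2(C)CCCC(C)(C)[C@@H]2C=C[C@@]1(C)O[Si](CC)(CC)CC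
F2 | step 11 | (E)-1-alkoxy-3-methylbuta-1,3-diene amide | CON(C)C(=O)C[C@@H](O/C=C/C(C)=C)[C@@H]1[C@@]2(C)CCCC(C)(C)[C@@H]2C=C[C@@]1(C)O[Si](CC)(CC)CC
F3 | step 11 | trienone without C6 oxygen | C=CC(=O)C[C@@H](O/C=C/C(C)=C)[C@@H]1[C@@]2(C)CCCC(C)(C)[C@@H]2C=C[C@@]1(C)O[Si](CC)(CC)CC
F4 | step 11 | cis-fused cycloadduct with CH2 at C6 | O=C1C[C@H]([C@@H]3[C@@]4(C)CCCC(C)(C)[C@@H]4C=C[C@@]3(C)O[Si](CC)(CC)CC)O[C@@H]2C=C(C)CC[C@H]12
F5 | step 11 | 6-hydroxy cycloadduct | O=C1C[C@H]([C@@H]3[C@@]4(C)CCCC(C)(C)[C@@H]4C=C[C@@]3(C)O[Si](CC)(CC)CC)O[C@@H]2C=C(C)[C@@H](O)C[C@H]12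
F6 | step 8 | silyl ketene N,O-acetal of 8 | C=C(O[Si](C)(C)C)N(C)OC
F7 | step 7 | (2S)-β-hydroxy amide, C2 epimer of 10 | CON(C)C(=O)C[C@H](O)[C@@H]1[C@@]2(C)CCCC(C)(C)[C@@H]2C=C[C@@]1(C)O[Si](CC)(CC)CC
F8 | step 7 | β-keto amide | CON(C)C(=O)CC(=O)[C@@H]1[C@@]2(C)CCCC(C)(C)[C@@H]2C=C[C@@]1(C)O[Si](CC)(CC)CC
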